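You cannot read free G from any run, since cedar and maple report only J and Z, so reckon it for Thursday's flask, where G trickles in.

| setting | cedar | maple | Thursday's | Friday's | Saturday's |
|---|---|---|---|---|---|
| X | 0.090 M | 0.090 M | 0.090 M | 0.090 M | 0.090 M (fed, over 50 min) |
| G | 0.90 equiv | 1.8 equiv | 0.900 equiv (fed, over 50 min) | 0.900 equiv | 0.900 equiv |
| D | 0.05 mol% | 0.05 mol% | 0.05 mol% | 0.05 mol% | 0.05 mol% |
| remark | run made earlier | run made earlier | all else is in the flask from the start; the feed brings no volume worth counting | everything together at the start | all else is in the flask from the start; the feed brings no volume worth counting |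
| time |  |  | 80 min | 80 min | 80 min |

| run | time / min | Z / % | J / % |
|---|---|---|---|
| cedar | 4.00 | 1.6 | 10.9 |
| cedar | 8.00 | 3.2 | 19.7 |
| cedar | 15.0 | 7.6 | 35.7 |
| cedar | 25.0 | 12.4 | 55.2 |
| cedar | 50.0 | 12.4 | 65.4 |
| maple | 1.50 | 0.3 | 3.7 |
| maple | 3.00 | 1.1 | 7.8 |
| maple | 5.00 | 2.7 | 12.5 |
| maple | 6.00 | 3.1 | 15.4 |
| maple | 8.00 | 5.8 | 17.5 |

(readings scatter by 0.5 percentage points)



- the flask with the highest amount of Z, in percent of the X charged ("all alike" if they lie within 1.5 percentage points) (Thursday's / Friday's / Saturday's / all alike)
- final Z, as a percentage of the X charged, in Thursday's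
- final Z, as a percentage of the X charged, in Friday's
- final Z, as a percentage of the X charged, in Saturday's

Take the speed of D from cedar: J plus Z at 15.0 min gives 0.0289 /min of the X charged per minute, and maple, with twice the G, gives 0.0291 /min at 8.00 min. Thursday's feed brings 0.0180 /min, so call the speed of D over the feed rate the headroom, 1.60. Because D is faster than the feed, expect G to hold at a steady state, where uptake equals feed and free G is the half-saturation level over headroom minus one.

Get that level from cedar, which slowed to 0.0243 /min between 15.0 min and 25.0 min. Cedar's end balance, J plus twice Z at 90.2%, puts two G in each Z, so mean G there was 0.245 of the X charged. That gives a half-saturation level of 0.0461 and a free G of 0.0764. Cedar's rise in Z, over J times G at 15.0 min, gives 0.0388 /min. Let J climb with the feed, and Z comes to 6.67%.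

Now reforge the weak link: that reckoning let G fall and held X steady, yet between those readings X in cedar fell from 56.7% to 32.4% of its charge. Count half of the slowing for G and the estimate of Z drops to 3.33%, so commit to the middle, 5.00%. Friday's repeats cedar, so read 12.4% there.

The forecast names Saturday's, with Z of 4% (1% to 9%) for Thursday's, below my figure, 12.6% for Friday's and 16% for Saturday's, and of Thursday's says: “The value depends on the poorly known affinity for G”.

Z ends at 5.16% in Thursday's, 12.6% in Friday's and 15.9% in Saturday's, so Saturday's holds the most.

    X + D ⇌ L (K = 26.0 /M, k = 1.60 × 10⁵ /M/min)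
    G + L ⇌ E (K = 530 /M, k = 2.60 × 10⁵ /M/min)
    E → D + J (k = 60.0 /min)
    G + J → Z (k = 0.470 /M/min)

In Thursday's flask, with headroom 1.60, G averaged 0.00446 M over the first 50.0 min while J climbed to 74.4% and Z to 4.41%, and after the feed D went on making J and G went on passing with J into Z until, by 80.0 min, G stood at 0%, Z at 5.16% and X at 15.1%. Scale the headroom with D for the neighbour of Thursday's with 0.013 mol%, and it is 0.417, under one; at 80.0 min that flask held G at 18.9% of its charge, X at 47.2% and Z at 20.1%.

The data were generated by integration for substances that don't exist, noise included.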